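Numbering the ring as 2-hydroxy-3-methyl-6-nonadecyl-1,4-benzoquinone, the route rests on a 3+3 disconnection across C3–C4 and C1–C6. It exploits the 2-methyl-1,3-dioxygen pattern at C2/C3/C4, a masked 2-methylcyclohexane-1,3-dione. One Michael–Claisen annulation joins ethyl 3-oxopentanoate (C1, C2, C3 and the methyl) to ethyl (E)-docos-2-enoate (C4, C5, C6 and the chain) and closes the six-membered ring; the activating ester on C1 is then lost as CO2. Dehydrogenation to the resorcinol and Fremy oxidation at C1, para to the C4 oxygen, complete the quinone.

Key step: step 2

Remark: the target has no stereocentre, so 6 and 7 are carried as stereoisomer and tautomer mixtures; the two ring CH2 groups of 7 (ring CH groups of 8) that flank the nonadecyl-bearing carbon are equivalent by symmetry, so oxidation at either one in step 4 gives the same quinone.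

Step 1
Reactants: 1 1-icosanol; 2 ethyl (triphenylphosphoranylidene)acetate
Product: 4 ethyl (E)-docos-2-enoate, via icosanal 3 (not isolated)
Conditions: TEMPO (10 mol%), PhI(OAc)2 (1.1 equiv), CH2Cl2, rt; then 2 (1.3 equiv), rt
Reagents that add atoms: none
Why: The TEMPO/PhI(OAc)2 oxoammonium oxidation should stop at the aldehyde, and the stabilised ylide should then give the (E)-enoate by Wittig olefination in the same flask; the alkene geometry has no bearing on step 2.

Step 2
Reactants: 4 ethyl (E)-docos-2-enoate; 5 ethyl 3-oxopentanoate
Product: 7 2-methyl-5-nonadecylcyclohexane-1,3-dione, via keto ester 6 (not isolated)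
Conditions: NaOEt (1.1 equiv), EtOH, reflux; then aq. KOH, reflux; then HCl to pH 1, reflux
Reagents that add atoms: none
Why: Ethoxide forms the stabilised enolate of 5, whose central carbon adds to the β-carbon of 4 (Michael addition) and so joins the nonadecyl-bearing carbon to the carbon that ends as quinone C1. Proton exchange then gives the enolate at the propionyl CH2, which attacks the ester carbonyl of the former enoate and expels ethoxide (Claisen condensation), joining the methyl-bearing carbon C3 to the C4 carbonyl. The closest known reaction is the classical Michael–Claisen preparation of 5-alkylcyclohexane-1,3-diones from an acetoacetate and a crotonate-type ester, used here with a 3-oxopentanoate so that the ring methyl is already in place. The six-membered ring closes by a 6-exo-trig acylation, and the stable enolate of the cyclic β-dicarbonyl 6 pulls the reversible steps forward. The selectivity needed is regiochemical and the substrates secure it: only the carbon between the two carbonyls of 5 is acidic enough to start the conjugate addition, and in the adduct only the propionyl carbon reaches the far ester through a six-membered transition state, while O-acylation to an enol lactone is reopened by ethoxide. The stereocentres of 6 form without control and do not matter, since they are enolisable or vanish in step 3, and hydroxide followed by acid then hydrolyses and decarboxylates the β-keto ester in the same flask.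

Step 3
Reactants: 7 2-methyl-5-nonadecylcyclohexane-1,3-dione
Product: 8 2-methyl-5-nonadecylbenzene-1,3-diol
Conditions: 10% Pd/C (cat.), triglyme, reflux, N2 stream
Reagents that add atoms: none
Why: Catalytic dehydrogenation of a cyclohexane-1,3-dione over Pd/C, driven by aromatisation and removal of H2, is the established way from 2-methylcyclohexane-1,3-diones to 2-methylresorcinols, and the saturated chain should be inert.

Step 4
Reactants: 8 2-methyl-5-nonadecylbenzene-1,3-diol
Product: 9 capiquinone C
Conditions: ON(SO3K)2 (2.5 equiv), KH2PO4, H2O/THF, rt
Reagents that add atoms: dipotassium nitrosodisulfonate (Fremy's salt), [K+].[K+].[O]N(S(=O)(=O)[O-])S(=O)(=O)[O-]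
Why: In the Teuber oxidation the nitroxyl radical should turn the phenol into a phenoxyl radical and deliver its oxygen to the free ring position para to one hydroxyl and ortho to the other, which gives the 2-hydroxy-1,4-benzoquinone directly, as is known for resorcinols.

Compound list
1 | 1-icosanol | CCCCCCCCCCCCCCCCCCCCO | starting material
2 | ethyl (triphenylphosphoranylidene)acetate | CCOC(=O)C=P(c1ccccc1)(c1ccccc1)c1ccccc1 | starting material
3 | icosanal (formed in the flask) | CCCCCCCCCCCCCCCCCCCC=O | intermediate
4 | ethyl (E)-docos-2-enoate | CCCCCCCCCCCCCCCCCCC/C=C/C(=O)OCC | intermediate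
5 | ethyl 3-oxopentanoate | CCC(=O)CC(=O)OCC | starting material
6 | ethyl 3-methyl-2,4-dioxo-6-nonadecylcyclohexane-1-carboxylate (formed in the flask as its sodium enolate, mixture of stereoisomers) | CCCCCCCCCCCCCCCCCCCC1CC(=O)C(C)C(=O)C1C(=O)OCC | intermediate
7 | 2-methyl-5-nonadecylcyclohexane-1,3-dione (racemic, largely enolised) | CCCCCCCCCCCCCCCCCCCC1CC(=O)C(C)C(=O)C1 | intermediate
8 | 2-methyl-5-nonadecylbenzene-1,3-diol (2-methyl-5-nonadecylresorcinol) | CCCCCCCCCCCCCCCCCCCc1cc(O)c(C)c(O)c1 | intermediate
9 | capiquinone C, 2-hydroxy-3-methyl-6-nonadecylcyclohexa-2,5-diene-1,4-dione | CCCCCCCCCCCCCCCCCCCC1=CC(=O)C(C)=C(O)C1=O | target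

Total step count: 4
Longest linear sequence: 4 steps (1 → 4 → 7 → 8 → 9)

Steps most likely to fail

Step 2. The Claisen closure through the less acidic and more hindered propionyl CH2 may be slow, so that retro-Michael cleavage and deconjugation of the enoate compete and the ring does not form. The fallback sets out from 4 and uses the proven acetoacetate donor, adding the methyl group afterwards. Compound 4 and ethyl acetoacetate with NaOEt in refluxing EtOH should give ethyl 2,4-dioxo-6-nonadecylcyclohexane-1-carboxylate F1. Hydrolysis and decarboxylation in the same flask (aq. KOH, then HCl, reflux) should give 5-nonadecylcyclohexane-1,3-dione F2. C-Methylation of F2 at the carbon between the two carbonyls (MeI, aq. KOH, reflux), the standard preparation of 2-methylcyclohexane-1,3-diones, comes back to the route at 7.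

Step 3. Hydrogen set free on the catalyst may reduce one carbonyl, with loss of an oxygen by dehydration, or dehydrogenation may stay incomplete at the temperature used. The fallback sets out from 7 and replaces catalytic dehydrogenation by a halogen-mediated oxidative aromatisation. Iodine (2 equiv) in refluxing methanol should form the methyl enol ether, iodinate it next to the remaining carbonyl and lose HI, giving 3-methoxy-2-methyl-5-nonadecylphenol F3. Demethylation of F3 with BBr3 in CH2Cl2 (−78 °C to rt) comes back to the route at 8.

Step 4. Phenoxyl radicals of the waxy substrate may couple with each other, or the electron-rich hydroxyquinone may be oxidised further, because contact with the aqueous radical salt is poor. The fallback sets out from 8 and brings in the oxygen by a two-electron sequence. Vilsmeier–Haack formylation (POCl3, DMF, MeCN, 0 °C to rt, then water) at the position ortho and para to the hydroxyls should give 2,4-dihydroxy-3-methyl-6-nonadecylbenzaldehyde F4. Dakin oxidation of F4 (H2O2, aq. NaOH, THF, 0 °C, under N2) should give 3-methyl-6-nonadecylbenzene-1,2,4-triol F5. Oxidation of F5 with air or Ag2O in ether comes back to the route at 9.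

Further compounds
F1 | step 2 | ethyl 2,4-dioxo-6-nonadecylcyclohexane-1-carboxylate | CCCCCCCCCCCCCCCCCCCC1CC(=O)CC(=O)C1C(=O)OCC
F2 | step 2 | 5-nonadecylcyclohexane-1,3-dione | CCCCCCCCCCCCCCCCCCCC1CC(=O)CC(=O)C1
F3 | step 3 | 3-methoxy-2-methyl-5-nonadecylphenol | CCCCCCCCCCCCCCCCCCCc1cc(O)c(C)c(OC)c1
F4 | step 4 | 2,4-dihydroxy-3-methyl-6-nonadecylbenzaldehyde | CCCCCCCCCCCCCCCCCCCc1cc(O)c(C)c(O)c1C=O
F5 | step 4 | 3-methyl-6-nonadecylbenzene-1,2,4-triol | CCCCCCCCCCCCCCCCCCCc1cc(O)c(C)c(O)c1O
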